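**Strategy.** Ring A is closed by forming the C1–C10 bond on a monocyclic ring B precursor. The quaternary carbon C10 of the ring A/ring B fusion is written as an exocyclic alkene C10=C20, and C1 as the N-tosylhydrazone of an aldehyde on the C5–C4–C3–C2 chain. Iron hydride hydrogen atom transfer turns C20 into the angular methyl and C10 into a tertiary radical that adds 6-exo to C1; loss of sulfinate and N2 then leaves C1H2. The precursor comes from (−)-verbenone: its six-membered ring is ring B, its gem-dimethyl carbon is C4, and the cyclobutane bond C4–C7, absent from the target, is cut by a radical ring opening that attaches the C3–C1 chain.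

Key step: step 7

Remark on numbering: every intermediate carries the labdane atom numbers of the target (C1–C20). In verbenone the carbonyl carbon is C10, the alpha carbon C9, the methyl-bearing alkene carbon C8 (its methyl is C17), the bridgeheads are C5 (next to the carbonyl) and C7, the gem-dimethyl carbon is C4 and the CH2 bridge is C6.

Assumption: the E and Z enoates formed in step 9 are separable by chromatography; only the E isomer is carried on.

Step 1
Reactants: 1 (1S,5S)-(−)-verbenone; 2 2-(2-bromoethyl)-2-methyl-1,3-dioxolane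
Product: 4 (1S,5R)-4,6,6-trimethyl-3-[2-(2-methyl-1,3-dioxolan-2-yl)ethyl]bicyclo[3.1.1]hept-3-en-2-one, via deconjugated alkylation product 3 (not isolated)
Conditions: KOtBu, DME, 0 °C to rt
Reagents that add atoms: none
Why: Deprotonation of the gamma methyl group gives the extended potassium dienolate (the bridgehead cannot enolize), which is alkylated at the alpha carbon C9 (deconjugative alkylation) and should reconjugate under the equilibrating conditions to the tetrasubstituted enone; no stereocentre is set.

Step 2
Reactants: 4 (1S,5R)-4,6,6-trimethyl-3-[2-(2-methyl-1,3-dioxolan-2-yl)ethyl]bicyclo[3.1.1]hept-3-en-2-one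
Product: 5 (1S,3S,5R)-6,6-dimethyl-4-methylidene-3-[2-(2-methyl-1,3-dioxolan-2-yl)ethyl]bicyclo[3.1.1]heptan-2-one (side chain syn to the gem-dimethyl bridge)
Conditions: LiN(iPr)2, THF, −78 °C; then AcOH, −78 °C
Reagents that add atoms: none
Why: Kinetic alpha-protonation of the extended lithium dienolate (deconjugation of an enone) should deliver the proton to C9 from the open face anti to the gem-dimethyl bridge, so that the side chain ends syn to the bridge, which is the C9 configuration of the target relative to C5.

Step 3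
Reactants: 5 (1S,3S,5R)-6,6-dimethyl-4-methylidene-3-[2-(2-methyl-1,3-dioxolan-2-yl)ethyl]bicyclo[3.1.1]heptan-2-one; 6 methyl acrylate
Product: 7 methyl 4-methyl-4-{(1S,3S)-4-methyl-3-[2-(2-methyl-1,3-dioxolan-2-yl)ethyl]-2-oxocyclohex-4-en-1-yl}pentanoate
Conditions: Fe(acac)3 (cat.), PhSiH3, EtOH/(CH2OH)2, 60 °C
Reagents that add atoms: none
Why: Mukaiyama-type metal-hydride hydrogen atom transfer to the exocyclic methylene gives the tertiary C8 radical, a cyclobutylcarbinyl radical that should open by strain-driven beta-scission of the C7–C4 bond to the C7=C8 alkene and the tertiary C4 radical, which is trapped by Giese addition to methyl acrylate and reduced; C5 and C9 are untouched and no new stereocentre forms.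

Step 4
Reactants: 7 methyl 4-methyl-4-{(1S,3S)-4-methyl-3-[2-(2-methyl-1,3-dioxolan-2-yl)ethyl]-2-oxocyclohex-4-en-1-yl}pentanoate
Product: 8 methyl 4-methyl-4-{(1S,3S)-4-methyl-2-methylidene-3-[2-(2-methyl-1,3-dioxolan-2-yl)ethyl]cyclohex-4-en-1-yl}pentanoate
Conditions: Zn, CH2Br2, TiCl4, THF/CH2Cl2, 0 °C to rt
Reagents that add atoms: dibromomethane, BrCBr
Why: Takai–Lombardo methylenation with the non-basic zinc/titanium methylene reagent should convert the hindered, enolizable C10 ketone into the exocyclic C10=C20 alkene without touching the ester, the ketal or the C9 stereocentre.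

Step 5
Reactants: 8 methyl 4-methyl-4-{(1S,3S)-4-methyl-2-methylidene-3-[2-(2-methyl-1,3-dioxolan-2-yl)ethyl]cyclohex-4-en-1-yl}pentanoate
Product: 9 4-methyl-4-{(1S,3S)-4-methyl-2-methylidene-3-[2-(2-methyl-1,3-dioxolan-2-yl)ethyl]cyclohex-4-en-1-yl}pentanal
Conditions: iBu2AlH, CH2Cl2, −78 °C; aqueous work-up
Reagents that add atoms: none
Why: Partial reduction of the unhindered methyl ester with iBu2AlH at low temperature should stop at the aluminium hemiacetal, which gives the C1 aldehyde on work-up.

Step 6
Reactants: 9 4-methyl-4-{(1S,3S)-4-methyl-2-methylidene-3-[2-(2-methyl-1,3-dioxolan-2-yl)ethyl]cyclohex-4-en-1-yl}pentanal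
Product: 10 (E)-N-tosylhydrazone of aldehyde 9
Conditions: TsNHNH2, MeOH, rt
Reagents that add atoms: p-toluenesulfonyl hydrazide, Cc1ccc(cc1)S(=O)(=O)NN
Why: Condensation of the aldehyde with the sulfonyl hydrazide (hydrazone formation) gives the C=N radical acceptor at C1 under neutral conditions that leave the ketal and both alkenes intact.

Step 7
Reactants: 10 (E)-N-tosylhydrazone of aldehyde 9
Product: 13 14,15-dinorlabd-7-en-13-one ethylene ketal, via cyclized tosylhydrazide 11 (not isolated), via alkyl diazene 12 (not isolated)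
Conditions: Fe(acac)3 (cat.), PhSiH3, EtOH/THF, 50 °C; then NaOAc, 80 °C
Reagents that add atoms: none
Why: An iron hydride generated from Fe(acac)3 and PhSiH3 transfers a hydrogen atom to the CH2 end of the exocyclic C10=C20 alkene (Markovnikov metal-hydride hydrogen atom transfer), the tertiary C10 radical adds to C1 of the tethered N-tosylhydrazone, the nitrogen radical is reduced to hydrazide 11, and warming with NaOAc eliminates p-toluenesulfinate to diazene 12, which loses N2 and leaves C1H2. The closest known reactions are the iron-hydride hydromethylation of alkenes with formaldehyde sulfonylhydrazones and the hydrogen-atom-transfer-triggered intramolecular coupling of alkenes with hydrazones. Ring A closes in the 6-exo-trig mode on the C=N bond. The new stereocentre C10 is controlled by C5 and C9: in a chair-like transition state the bulky C5–C4 bond stays equatorial on ring B and C1 reaches C10 equatorially from the alpha face, anti to the adjacent beta-oriented C9 side chain, so that C20 ends axial (beta) and trans to H5, the same sense as in radical polyene cyclizations that close a ring onto a ring-bound tertiary radical. The step needs hydrogen atom transfer to the 1,1-disubstituted alkene in preference to the trisubstituted C7=C8 alkene, which the lower substitution and better access of the methylene should secure, and ring closure faster than reduction of the C10 radical, which the high rate of radical addition to sulfonylhydrazones should secure.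

Step 8
Reactants: 13 14,15-dinorlabd-7-en-13-one ethylene ketal
Product: 14 14,15-dinorlabd-7-en-13-one
Conditions: PPTS (cat.), acetone/H2O, 50 °C
Reagents that add atoms: water, O
Why: Acid-catalysed ketal hydrolysis should free the C13 methyl ketone, the trisubstituted ring alkene being stable to the mild acid.

Step 9
Reactants: 14 14,15-dinorlabd-7-en-13-one
Product: 15 ethyl (13E)-labda-7,13-dien-15-oate
Conditions: (EtO)2P(O)CH2CO2Et, NaH, THF, 0 °C to reflux
Reagents that add atoms: triethyl phosphonoacetate, CCOC(=O)CP(=O)(OCC)OCC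
Why: Horner–Wadsworth–Emmons olefination of the methyl ketone with the stabilized phosphonate anion should give the trisubstituted enoate with the E isomer favoured, the minor Z isomer being removed by chromatography.

Step 10
Reactants: 15 ethyl (13E)-labda-7,13-dien-15-oate
Product: 16 ethyl (13E)-7α,8α-epoxylabd-13-en-15-oate
Conditions: mCPBA, NaHCO3, CH2Cl2, 0 °C
Reagents that add atoms: 3-chloroperoxybenzoic acid, OOC(=O)c1cccc(Cl)c1
Why: Prilezhaev epoxidation should take place at the electron-rich trisubstituted C7=C8 alkene and not at the electron-poor enoate, from the alpha face because the beta face is screened by the axial C20 methyl and the C9 side chain, which sets C7 and C8 with oxygen alpha.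

Step 11
Reactants: 16 ethyl (13E)-7α,8α-epoxylabd-13-en-15-oate
Product: 17 (13E)-labd-13-ene-8α,15-diol
Conditions: LiAlH4, THF, 0 °C to reflux
Reagents that add atoms: none
Why: Hydride reduction with LiAlH4 should open the trisubstituted epoxide by attack at the secondary C7, which keeps the C8–O bond and thus the 8α tertiary alcohol, and should reduce the enoate by 1,2-addition to the allylic alcohol.

Step 12
Reactants: 17 (13E)-labd-13-ene-8α,15-diol
Product: 18 (13E)-8α-hydroxylabd-13-en-15-yl acetate (CNP0268033.1)
Conditions: Ac2O, pyridine, 0 °C to rt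
Reagents that add atoms: acetic anhydride, CC(=O)OC(C)=O
Why: Selective esterification with acetic anhydride and pyridine should acetylate only the primary allylic hydroxyl, the tertiary C8 hydroxyl being too hindered to react.

**Compound list**

1 | (1S,5S)-(−)-verbenone, (1S,5S)-4,6,6-trimethylbicyclo[3.1.1]hept-3-en-2-one | CC1=CC(=O)[C@H]2C[C@@H]1C2(C)C | starting material
2 | 2-(2-bromoethyl)-2-methyl-1,3-dioxolane | CC1(CCBr)OCCO1 | starting material
3 | (1S,3R,5R)-6,6-dimethyl-4-methylidene-3-[2-(2-methyl-1,3-dioxolan-2-yl)ethyl]bicyclo[3.1.1]heptan-2-one (side chain anti to the gem-dimethyl bridge) | C=C1[C@@H](CCC3(C)OCCO3)C(=O)[C@H]2C[C@@H]1C2(C)C | intermediate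
4 | (1S,5R)-4,6,6-trimethyl-3-[2-(2-methyl-1,3-dioxolan-2-yl)ethyl]bicyclo[3.1.1]hept-3-en-2-one | CC1=C(CCC3(C)OCCO3)C(=O)[C@H]2C[C@@H]1C2(C)C | intermediate
5 | (1S,3S,5R)-6,6-dimethyl-4-methylidene-3-[2-(2-methyl-1,3-dioxolan-2-yl)ethyl]bicyclo[3.1.1]heptan-2-one (side chain syn to the gem-dimethyl bridge) | C=C1[C@H](CCC3(C)OCCO3)C(=O)[C@H]2C[C@@H]1C2(C)C | intermediate
6 | methyl acrylate | C=CC(=O)OC | starting material
7 | methyl 4-methyl-4-{(1S,3S)-4-methyl-3-[2-(2-methyl-1,3-dioxolan-2-yl)ethyl]-2-oxocyclohex-4-en-1-yl}pentanoate | CC1=CC[C@@H](C(C)(C)CCC(=O)OC)C(=O)[C@H]1CCC2(C)OCCO2 | intermediate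
8 | methyl 4-methyl-4-{(1S,3S)-4-methyl-2-methylidene-3-[2-(2-methyl-1,3-dioxolan-2-yl)ethyl]cyclohex-4-en-1-yl}pentanoate | CC1=CC[C@@H](C(C)(C)CCC(=O)OC)C(=C)[C@H]1CCC2(C)OCCO2 | intermediate
9 | 4-methyl-4-{(1S,3S)-4-methyl-2-methylidene-3-[2-(2-methyl-1,3-dioxolan-2-yl)ethyl]cyclohex-4-en-1-yl}pentanal | CC1=CC[C@@H](C(C)(C)CCC=O)C(=C)[C@H]1CCC2(C)OCCO2 | intermediate
10 | (E)-N-tosylhydrazone of aldehyde 9 | CC1=CC[C@@H](C(C)(C)CC/C=N/NS(=O)(=O)c3ccc(C)cc3)C(=C)[C@H]1CCC2(C)OCCO2 | intermediate
11 | 1-(2-tosylhydrazinyl)-14,15-dinorlabd-7-en-13-one ethylene ketal (C1 epimers) | CC1(CC[C@@H]2[C@@]3(C)C(NNS(=O)(=O)c4ccc(C)cc4)CCC(C)(C)[C@@H]3CC=C2C)OCCO1 | intermediate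
12 | 1-diazenyl-14,15-dinorlabd-7-en-13-one ethylene ketal (C1 epimers) | CC1(CC[C@@H]2[C@@]3(C)C(N=N)CCC(C)(C)[C@@H]3CC=C2C)OCCO1 | intermediate
13 | 14,15-dinorlabd-7-en-13-one ethylene ketal (5α-H, 9α-H, 10β-methyl) | CC1(CC[C@@H]2[C@@]3(C)CCCC(C)(C)[C@@H]3CC=C2C)OCCO1 | intermediate
14 | 14,15-dinorlabd-7-en-13-one | CC(=O)CC[C@@H]1[C@@]2(C)CCCC(C)(C)[C@@H]2CC=C1C | intermediate
15 | ethyl (13E)-labda-7,13-dien-15-oate | CCOC(=O)/C=C(\C)CC[C@@H]1[C@@]2(C)CCCC(C)(C)[C@@H]2CC=C1C | intermediate
16 | ethyl (13E)-7α,8α-epoxylabd-13-en-15-oate | CCOC(=O)/C=C(\C)CC[C@@H]1[C@@]2(C)CCCC(C)(C)[C@@H]2C[C@H]3O[C@@]13C | intermediate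
17 | (13E)-labd-13-ene-8α,15-diol | OC/C=C(\C)CC[C@@H]1[C@@]2(C)CCCC(C)(C)[C@@H]2CC[C@@]1(C)O | intermediate
18 | (13E)-8α-hydroxylabd-13-en-15-yl acetate | CC(=O)OC/C=C(\C)CC[C@@H]1[C@@]2(C)CCCC(C)(C)[C@@H]2CC[C@@]1(C)O | target

**Total step count:** 12. **Longest linear sequence:** 12 steps (1 to 18).

**Steps most likely to fail**

1. Step 7. The radical ring closure may show poor facial selectivity at C10 (cis ring fusion), hydrogen atom transfer may go to the C7=C8 alkene, or the C10 radical may be reduced before it cyclizes. The fallback closes ring A ionically, by intramolecular alkylation of an exocyclic nitrile anion, a closure that should favour the equatorial (trans) mode. It sets out from 8: hydroboration of the exocyclic alkene with 9-BBN and oxidation with NaBO3 should give hydroxymethyl ester F1. One-pot oxidation with TEMPO, PhI(OAc)2 and NH4OAc should give nitrile ester F2. LiBH4 should reduce only the ester to nitrile alcohol F3, and I2, PPh3 and imidazole should give nitrile iodide F4. KN(SiMe3)2 in THF should then form the C1–C10 bond by alkylation of the C10 nitrile anion to angular nitrile F5. iBu2AlH should give angular aldehyde F6, and Wolff–Kishner reduction (N2H4·H2O, KOH, diethylene glycol, 200 °C) turns the formyl group into the C20 methyl. The fallback comes back to the route at 13.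

2. Step 3. The first tertiary radical may be trapped before the cyclobutane opens, the ring-opened radical may undergo a 1,2-acyl shift or simple reduction, or the C9 configuration may be lost under the conditions. The fallback opens the ring ionically and forms the C4–C3 bond in a separate tin-mediated Giese addition. It sets out from 5: anhydrous HBr in CH2Cl2 at −78 °C should protonate the exocyclic alkene, cleave the cyclobutane as in the pinene-to-terpinyl opening and capture bromide to give tertiary bromide F7. Bu3SnH, AIBN and methyl acrylate 6 in benzene at 80 °C should then give the keto ester. The fallback comes back to the route at 7.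

3. Step 4. The methylene reagent may fail to add to the doubly alpha-branched ketone, or enolization may move the C7=C8 bond into conjugation. The fallback is a Peterson olefination. It sets out from 7: non-basic addition of Me3SiCH2MgCl/CeCl3 at −78 °C should give beta-hydroxysilane F8, and syn elimination with KH in THF should give the alkene. The fallback comes back to the route at 8.

**Further compounds**

F1 | step 7 | hydroxymethyl ester, methyl 4-{(1R,3R)-2-(hydroxymethyl)-4-methyl-3-[2-(2-methyl-1,3-dioxolan-2-yl)ethyl]cyclohex-4-en-1-yl}-4-methylpentanoate (C10 epimers) | CC1=CC[C@@H](C(C)(C)CCC(=O)OC)C(CO)[C@H]1CCC2(C)OCCO2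
F2 | step 7 | nitrile ester, methyl 4-{(1R,3R)-2-cyano-4-methyl-3-[2-(2-methyl-1,3-dioxolan-2-yl)ethyl]cyclohex-4-en-1-yl}-4-methylpentanoate (C10 epimers) | CC1=CC[C@@H](C(C)(C)CCC(=O)OC)C(C#N)[C@H]1CCC2(C)OCCO2
F3 | step 7 | nitrile alcohol, (2R,6R)-6-(5-hydroxy-2-methylpentan-2-yl)-3-methyl-2-[2-(2-methyl-1,3-dioxolan-2-yl)ethyl]cyclohex-3-ene-1-carbonitrile (C10 epimers) | CC1=CC[C@@H](C(C)(C)CCCO)C(C#N)[C@H]1CCC2(C)OCCO2
F4 | step 7 | nitrile iodide, (2R,6R)-6-(5-iodo-2-methylpentan-2-yl)-3-methyl-2-[2-(2-methyl-1,3-dioxolan-2-yl)ethyl]cyclohex-3-ene-1-carbonitrile (C10 epimers) | CC1=CC[C@@H](C(C)(C)CCCI)C(C#N)[C@H]1CCC2(C)OCCO2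
F5 | step 7 | angular nitrile, 13,13-ethylenedioxy-14,15-dinorlabd-7-ene-20-nitrile | CC1(CC[C@@H]2[C@@]3(C#N)CCCC(C)(C)[C@@H]3CC=C2C)OCCO1
F6 | step 7 | angular aldehyde, 13,13-ethylenedioxy-14,15-dinorlabd-7-en-20-al | CC1(CC[C@@H]2[C@@]3(C=O)CCCC(C)(C)[C@@H]3CC=C2C)OCCO1
F7 | step 3 | tertiary bromide, (2S,6R)-6-(2-bromopropan-2-yl)-3-methyl-2-[2-(2-methyl-1,3-dioxolan-2-yl)ethyl]cyclohex-3-en-1-one | CC1=CC[C@@H](C(C)(C)Br)C(=O)[C@H]1CCC2(C)OCCO2
F8 | step 4 | beta-hydroxysilane, methyl 4-{(1S,3S)-2-hydroxy-4-methyl-3-[2-(2-methyl-1,3-dioxolan-2-yl)ethyl]-2-[(trimethylsilyl)methyl]cyclohex-4-en-1-yl}-4-methylpentanoate (C10 epimers) | CC1=CC[C@@H](C(C)(C)CCC(=O)OC)C(O)(C[Si](C)(C)C)[C@H]1CCC2(C)OCCO2
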